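Each step that uses reagent makes one by-product, so c(by-product) plus c(reagent) counts what has crossed from the gas, net, and I began from that count.

    substrate + reagent → single product + by-product (k1 = 0.517 M⁻¹ min⁻¹)
    substrate + reagent → other mono adduct + by-product (k2 = 0.832 M⁻¹ min⁻¹)
    reagent + single product → bis adduct + by-product (k3 = 0.248 M⁻¹ min⁻¹)
    reagent + other mono adduct → bis adduct + by-product (k4 = 0.0174 M⁻¹ min⁻¹)
    gas ⇌ reagent, rate k5*(csat - [reagent]) (k5 = 0.0548 min⁻¹, csat = 48 mM)

the same everywhere: gas 48 mM (held); time 6.0 h
- elm: substrate 0.25 M
- ash: substrate 0.50 M
- birch: substrate 1.0 M
- oak: substrate 2.0 M

- at the start none of reagent is dissolved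
- "hardly changes" means that all values lie within two and a half points (for a concentration: within two and a half percent of the largest)
- run time (elm): 6.0 h

1. amount of single product at the end, in percent of the substrate charged for elm, ash, birch, oak, in this order
2. the shape of the row from first to last (falls all the way / falls, then rises / rises all the way / hardly changes / rises, then falls)

Crossing is fastest while c(reagent) stays near zero, at k5·csat. So I named the supply ceiling, the reagent that can cross in the run at that pace: 0.947 M. Divided by each charge, it gives the offer:

| flask | offer, reagent per substrate charged |
|---|---|
| elm | 3.79 |
| ash | 1.89 |
| birch | 0.947 |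
| oak | 0.473 |

Was the ceiling reachable? Reagent is used at first order in c(reagent), with rate constant (k1+k2)·c(substrate). At the start of oak this is 2.70 min⁻¹, much faster than k5, so crossing is the rate-limiting step and by-product should grow at zero order.

But that lasts only while substrate does. Once elm has lost its substrate, the use constant can reach only k3·c(single product), 0.0620 min⁻¹ even with the whole charge as single product, which is about k5. So c(reagent) must climb and crossing must slow. I therefore trusted the offer for birch and oak, where it stays below one, and took it as an upper bound for elm and ash.

Next, what does an offer yield? c(reagent) multiplies each consuming rate, so it cancels from their ratios. Against the exposure, the time integral of c(reagent), the fractions of the charge follow one curve. Substrate decays with 1.35 M⁻¹ min⁻¹, and single product forms and decays with k3. That curve tops at an exposure of 92.3 M·s, with single product at 26.2% of the charge, where 0.957 reagent has been used per substrate. The ceiling then puts the best charge at 0.989 M, so I expected a rise and then a fall. With bis adduct neglected, oak came to 17.0%.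

The forecast gave 4%, 13.6%, 25.7% and 16.2%, rises, then falls, with “the best yield falls near 1 M”, and its oak is lower than mine.

The flasks gave 3.99%, 13.7%, 25.7% and 16.2%: rises, then falls, with the turn read at 0.89 M, below my 0.989 M. In oak, by-product plus reagent stood at 0.923 M after 6.00 h, which is 97.4% of the ceiling. In elm at 1.59 h, reagent was made only 1.09 times faster than it was used, and by 6.00 h the same count in elm had reached 0.402 M, or 42.5% of the ceiling.

All constants stand for no real mixture; the run is a simulation.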